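## The problem

The target 17 is a depside. Ring B, a 2,4-dihydroxy-6-methylbenzoyl (orsellinoyl) unit, is joined through an aryl ester to O4 of ring A, a 2-heptyl-4,6-dihydroxybenzoic acid. There is no stereocentre, so the difficulty lies in regiochemistry and in the order of unmasking. Ring A is 1,2,3,5-tetrasubstituted, with the C1 carboxyl wedged between the C2 heptyl group and the C6 oxygen; substitution of a 5-alkylresorcinol reaches this pattern only as one of several isomers. The two ring A oxygens must be told apart, because O4 is acylated and O6 stays free. The ester between the rings does not survive hydroxide, alkoxide or hot nucleophiles, and the free 2-hydroxybenzoic acid of ring A loses CO2 on heating. The final operations must therefore be non-basic and cold, and no ester that needs saponification may be left for the end. The key step is possible because C4–O and C6–O are meta, C3 and C5 carry hydrogen and C1 carries a carbon substituent. This is the pattern laid down when a ketene carbonyl carbon (C4), a terminal alkoxyalkyne (C5–H, C6–OR), the ketene alpha-carbon with its ester (C1) and a 1,1-disubstituted vinyl group (C2–heptyl, C3) are stitched into a benzene ring, and it delivers O4 free and O6 masked.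

## Retrosynthesis

**Unmasking (17 from 16).** Four alkyl–oxygen bonds are cut: O6–ethyl on ring A, the two benzyl–oxygen bonds on ring B and the benzyl–oxygen bond of the ring A ester. The ethyl group is a consequence of the ring synthesis, which uses the commercial alkoxyalkyne 6. Because it ends up ortho to the C1 carboxyl, chelation-assisted Lewis-acid dealkylation can remove it, and with benzyl as every other protecting group one reagent removes all four. The neighbouring options are worse: hydrogenolysis alone would leave the ethyl ether, and an ester needing hydroxide would cost the depside bond. Compound 16 is no simpler in skeleton than 17, but it has no acidic hydrogen and is easy to purify. The forward step must cleave alkyl–oxygen bonds only and leave the acyl–oxygen bond between the rings intact.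

**Depside bond (16 from 11 and 14).** The C(=O)–O4 bond between the rings is cut, giving the ring A phenol 11 and the ring B acid 14. This cut divides the molecule into two benzene units of similar size. Compound 11 has exactly one free hydroxyl, at C4, so the acylation poses no regiochemical question. The forward reaction must acylate a phenol with a di-ortho-substituted benzoic acid without base; activation as the mixed anhydride 15 does this.

**Ring B acid (14 from 13, 13 from 12).** Only protecting-group bonds are cut. Compound 14 is orsellinic acid 12 with both phenols benzylated, reached by perbenzylation to 13 and hydrolysis of the ester. Benzyl rather than methyl ethers are chosen because they fall in the same final step as the ethyl ether of ring A.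

**Ring A (11 from 5 and 6).** Ring A is taken apart at four bonds: C1–C2, C1–C6, C4–C5 and C3–C4. This leaves two pieces:
- the acyclic diazo keto ester 5, which holds C1 with its carboxyl, C2 with the heptyl chain, C3 and C4;
- the alkyne 6, which brings C5 and C6 with its oxygen.

Cuts of one or two ring bonds (aldol folding of a polycarbonyl chain, a (4+2) addition to an ynoate) rely on a chain that can fold in several ways or on a sluggish dienophile. Here each substituent position is fixed by the component that carries it. The free hydroxyl at C4 comes from the ketone oxygen of 5 and the ether at C6 from 6, which is the differentiation the depside bond needs. In the forward direction 5 must lose N2 and rearrange to vinylketene 7, and 7 must add 6 across its C=C bond to give cyclobutenone 8. Opening to dienylketene 9, closure to dienone 10 and enolization then follow. The demand is periselectivity: (2+2) addition at the ketene C=C, not hetero-(4+2) addition through the ester carbonyl.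

**Diazo keto ester (5 from 4, 4 from 2 and 3).** The bond between the diazo carbon and the carbinol carbon is cut. Compound 4 is the adduct of benzyl diazoacetate 3 and enal 2, and oxidation of its hydroxyl gives 5. Bringing the diazo group in with the nucleophile avoids a diazo transfer onto a polymerization-prone vinyl keto ester. The forward reactions must be a 1,2-addition to the enal in preference to reaction at its C=C bond, and a neutral oxidation.

**Enal (2 from 1).** The C=CH2 bond is cut; 2 is nonanal 1 with a methylene group on its alpha-carbon. All carbons of ring A are then traced to commercial materials: 1 gives C2, C4 and the heptyl chain, a one-carbon aldehyde gives C3, 3 gives C1 and the carboxyl, and 6 gives C5 and C6.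

## Roads not taken

**Alternative 1:** The cut runs through both bonds to the depside carbonyl carbon, the aryl–C(=O) bond of ring B and the C(=O)–O4 bond. In the forward step Pd(OAc)2 with Xantphos would join 1,5-bis(benzyloxy)-2-iodo-3-methylbenzene A2, carbon monoxide and the 4-hydroxyl of benzyl 2-heptyl-4,6-dihydroxybenzoate A3. The product is benzyl 4-{[2,4-bis(benzyloxy)-6-methylbenzoyl]oxy}-2-heptyl-6-hydroxybenzoate A1.
- Merits: ring B enters without a hindered benzoic acid ever being made, so steps 5 and 6 of the chosen route would not be needed. The chelated 6-hydroxyl of A3 needs no protection. All protecting groups of A1 are benzyl, so the end is a neutral hydrogenolysis. In this respect the road is better than the chosen one, whose ring A arrives with an ethyl ether that demands a Lewis acid.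
- Weak points: the carbonylation does not address the real problem, the construction of ring A, and A3 must still come from another ring synthesis. A2 is electron-rich and di-ortho-substituted, so after oxidative addition to zerovalent palladium, CO insertion competes with hydrodehalogenation. The hindered acylpalladium must be captured by a phenol, a weaker nucleophile than an alcohol, in the presence of base that puts the product aryl ester at risk of acyl transfer.
- Comparison: this is a new way to make a bond that classical acylation already makes for exactly these partners. The chosen plan puts its novelty where the target is hard, and its ring synthesis delivers the O4/O6 differentiation.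

**Alternative 2:** The cut is the C1–C2 bond of ring A, which opens the ring to 3,5,7-trioxotetradecanoic acid A4. In buffered, near-neutral water, C2 of the chain would add to the C7 ketone; dehydration and enolization would give 2-heptyl-4,6-dihydroxybenzoic acid A5.
- Merits: the step copies the biosynthesis and needs no protecting group. A5 is one carboxyl benzylation away from A3, whose chelated 6-hydroxyl leaves O4 as the reactive site. If the cyclization were clean this would be the shortest road to ring A, shorter than the chosen one, and it would end with hydrogenolysis.
- Weak points: A4 is a 3-oxo acid that decarboxylates readily. A chain with three ketones and a carboxyl has competing closures: lactonization of the C5 enol onto the carboxyl, dehydrative closure between the C3 and C7 oxygens, and Claisen-type attack of C6 on C1. Which closure wins depends on pH and counter-ion, not on anything in the substrate. Making A4 requires polyanion chemistry.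
- Comparison: in the chosen plan the connectivity of ring A is dictated by the atoms that three stable components bring, and no folding ambiguity exists. Against the brevity of this road the chosen plan sets that certainty of constitution, at the price of an untested cycloaddition.

**Alternative 3:** The cut is at C1–C6 and C2–C3. Benzyl dec-2-ynoate A6 and 1,1-dimethoxy-3-(trimethylsilyloxy)buta-1,3-diene A7 would undergo (4+2) cycloaddition. Loss of the elements of methanol and desilylation would aromatize the adduct to benzyl 2-heptyl-4-hydroxy-6-methoxybenzoate A8.
- Merits: A8 has the same oxygen differentiation as 11 (O4 free, O6 as ether). Regiochemistry is fixed by pairing the nucleophilic diene terminus with the ynoate beta-carbon. The reaction type is established for alkynoates, with no diazo compound and no photochemistry. The methyl ether of A8 should be cleaved by chelation-assisted dealkylation more readily than the ethyl ether of 11. In reliability of the ring-forming step this road is at least as good as the chosen one and probably better.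
- Weak points: an ynoate with an unactivated alkyl group at the beta-carbon is a sluggish dienophile, and the heating it needs is hard on the moisture- and heat-sensitive ketene acetal A7. Both components must be prepared. Only two ring bonds are formed.
- Comparison: the step count would be similar. The chosen plan sets against it four ring bonds formed in one operation from three commercial building blocks, and a cycloaddition between a ketene and an electron-rich alkyne that is fast at room temperature, so no slow partner has to be forced.

Key step: step 4

Remark on the chemistry: ring A locants of the target (C1 carboxyl, C2 heptyl, C4 and C6 oxygen) are used for all ring A compounds; 4 and 8 are racemic and their stereocentres do not reach the target.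

## Route

Step 1
Reactants: 1 nonanal
Product: 2 2-methylidenenonanal
Conditions: aq. HCHO (37%), pyrrolidine (10 mol%), EtCO2H (10 mol%), i-PrOH, 45 °C
Reagents that add atoms: formaldehyde, C=O
Why: Amine-catalysed Mannich condensation of the aldehyde with formaldehyde followed by elimination (alpha-methylenation of an aldehyde) is general for unbranched aliphatic aldehydes; no stereocentre is formed.

Step 2
Reactants: 2 2-methylidenenonanal; 3 benzyl diazoacetate
Product: 4 benzyl 2-diazo-3-hydroxy-4-methylideneundecanoate (racemic)
Conditions: 3, LiN(i-Pr)2, THF, –78 °C; then 2, –78 °C; AcOH quench
Reagents that add atoms: none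
Why: Aldol-type addition of the lithiated diazo ester to the aldehyde carbonyl is fast at –78 °C, so 1,2-addition should outrun conjugate addition and 1,3-dipolar cycloaddition of the diazo group to the enal C=C; the carbinol centre forms as a racemate and is removed in step 3.

Step 3
Reactants: 4 benzyl 2-diazo-3-hydroxy-4-methylideneundecanoate
Product: 5 benzyl 2-diazo-4-methylidene-3-oxoundecanoate
Conditions: 2-iodoxybenzoic acid (IBX), DMSO, rt
Reagents that add atoms: none
Why: Oxidation of 2-diazo-3-hydroxy esters to 2-diazo-3-oxo esters with 2-iodoxybenzoic acid is a standard neutral method that leaves the acceptor-stabilized diazo group and the alkene untouched; it erases the only stereocentre.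

Step 4
Reactants: 5 benzyl 2-diazo-4-methylidene-3-oxoundecanoate; 6 ethoxyethyne
Product: 11 benzyl 6-ethoxy-2-heptyl-4-hydroxybenzoate, via vinylketene 7 (not isolated), via vinylcyclobutenone 8 (not isolated), via dienylketene 9 (not isolated), via cyclohexadienone 10 (not isolated)
Conditions: hν (254 nm, quartz), 6 (4 equiv), ClCH2CH2Cl (dry, degassed), rt; then 80 °C
Reagents that add atoms: none
Why: Proposed new method: irradiation expels N2 from 5 and the non-1-en-2-yl group shifts from the ketone carbon to the carbene carbon (photochemical Wolff rearrangement, which makes the C1–C2 bond) to give the ester-bearing vinylketene 7. The nucleophilic CH terminus of 6 bonds to the electrophilic ketene carbonyl carbon (C4–C5) and the ethoxy-bearing carbon to the ketene alpha-carbon (C1–C6) in a (2+2) cycloaddition that gives cyclobutenone 8; this regiochemistry follows from the polarization of both partners and places the ethoxy group at C6 next to the ester. Four-electron conrotatory opening of 8 gives dienylketene 9, and ring A, the only ring that persists, closes by six-electron disrotatory electrocyclization of 9 (C3–C4), after which dienone 10 enolizes to the phenol, the former ketone carbon of 5 becoming C4–OH. The closest known reaction is the Danheiser benzannulation of alpha,beta-unsaturated alpha-diazo ketones with alkoxy- and siloxyalkynes, which runs through the same four events; what has not been shown is a vinylketene that carries an ester on its alpha-carbon, as a 2-diazo-3-oxo ester must give. No stereocentre survives the step: the quaternary carbon of 8 is racemic and becomes planar on ring opening. The step needs alkenyl rather than benzyloxy migration in the Wolff shift, which the much higher migratory aptitude of the carbon substituent on the ketone side of a 2-diazo-3-oxo ester should secure, and it needs the alkyne to add across the ketene C=C and not across the ester-carbonyl/ketene heterodiene in a (4+2) sense. The latter rests on an ester carbonyl being a far poorer four-electron partner than a ketone carbonyl and on the known speed of ketene–ynol ether (2+2) addition at room temperature, helped by the excess of 6. If 8 opens with the vinyl group turned away from the ketene, the opening is reversible whereas aromatization from the productive isomer 9 is not, so material should funnel to 11.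

Step 5
Reactants: 12 orsellinic acid (2,4-dihydroxy-6-methylbenzoic acid)
Product: 13 benzyl 2,4-bis(benzyloxy)-6-methylbenzoate
Conditions: BnBr (3.5 equiv), K2CO3, DMF, rt → 60 °C
Reagents that add atoms: benzyl bromide, BrCc1ccccc1
Why: Carboxylate alkylation and Williamson ether synthesis; the carboxylate is benzylated first at room temperature, which guards the acid against decarboxylation before the mixture is warmed to alkylate both phenols, the chelated 2-hydroxyl last.

Step 6
Reactants: 13 benzyl 2,4-bis(benzyloxy)-6-methylbenzoate
Product: 14 2,4-bis(benzyloxy)-6-methylbenzoic acid
Conditions: KOH, DMSO–H2O, 90 °C; then aq. HCl, 0 °C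
Reagents that add atoms: potassium hydroxide, [K+].[OH-]
Why: Saponification of the di-ortho-substituted ester needs hot KOH in aqueous DMSO but should be clean, because aryl benzyl ethers are inert to hydroxide; acidification gives the free acid.

Step 7
Reactants: 11 benzyl 6-ethoxy-2-heptyl-4-hydroxybenzoate; 14 2,4-bis(benzyloxy)-6-methylbenzoic acid
Product: 16 benzyl 4-{[2,4-bis(benzyloxy)-6-methylbenzoyl]oxy}-6-ethoxy-2-heptylbenzoate, via mixed trifluoroacetic anhydride 15 (not isolated)
Conditions: (CF3CO)2O, toluene, 0 °C → rt
Reagents that add atoms: none
Why: Depside esterification through the mixed trifluoroacetic anhydride 15 is the classical way to acylate a phenol with a di-ortho-substituted, electron-rich benzoic acid, since the acyl group is transferred with acylium character and hindrance at the carbonyl matters little. Compound 11 offers a single unhindered hydroxyl, and no base is present that could cleave the product.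

Step 8
Reactants: 16 benzyl 4-{[2,4-bis(benzyloxy)-6-methylbenzoyl]oxy}-6-ethoxy-2-heptylbenzoate
Product: 17 4-[(2,4-dihydroxy-6-methylbenzoyl)oxy]-2-heptyl-6-hydroxybenzoic acid
Conditions: BCl3 (8 equiv), C6HMe5 (10 equiv), CH2Cl2, –78 → 0 °C; then H2O
Reagents that add atoms: none
Why: Lewis-acid dealkylation: BCl3 cleaves aryl benzyl ethers at low temperature with pentamethylbenzene as a non-basic cation trap, removes the benzyl ester by alkyl–oxygen cleavage, and dealkylates the ethyl ether because boron is chelated between O6 and the C1 carboxyl. Aryl esters such as the depside link are not opened by acyl–oxygen fission under these conditions, and the free acid sees neither base nor heat.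

## Compound list

1 | nonanal | CCCCCCCCC=O | starting material
2 | 2-methylidenenonanal | CCCCCCCC(=C)C=O | intermediate
3 | benzyl diazoacetate | [N-]=[N+]=CC(=O)OCc1ccccc1 | starting material
4 | benzyl 2-diazo-3-hydroxy-4-methylideneundecanoate (racemic) | CCCCCCCC(=C)C(O)C(=[N+]=[N-])C(=O)OCc1ccccc1 | intermediate
5 | benzyl 2-diazo-4-methylidene-3-oxoundecanoate | CCCCCCCC(=C)C(=O)C(=[N+]=[N-])C(=O)OCc1ccccc1 | intermediate
6 | ethoxyethyne | CCOC#C | starting material
7 | benzyl 3-methylidene-2-(oxomethylidene)decanoate (vinylketene, not isolated) | O=C=C(C(=O)OCc1ccccc1)C(=C)CCCCCCC | intermediate
8 | benzyl 2-ethoxy-1-(non-1-en-2-yl)-4-oxocyclobut-2-ene-1-carboxylate (racemic, not isolated) | O=C1C=C(OCC)C1(C(=O)OCc1ccccc1)C(=C)CCCCCCC | intermediate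
9 | benzyl (2Z)-3-ethoxy-2-(non-1-en-2-yl)-5-oxopenta-2,4-dienoate (dienylketene, not isolated) | O=C=C/C(OCC)=C(/C(=O)OCc1ccccc1)C(=C)CCCCCCC | intermediate
10 | benzyl 6-ethoxy-2-heptyl-4-oxocyclohexa-1,5-diene-1-carboxylate (not isolated) | CCCCCCCC1=C(C(=O)OCc2ccccc2)C(OCC)=CC(=O)C1 | intermediate
11 | benzyl 6-ethoxy-2-heptyl-4-hydroxybenzoate | CCCCCCCc1cc(O)cc(OCC)c1C(=O)OCc1ccccc1 | intermediate
12 | orsellinic acid (2,4-dihydroxy-6-methylbenzoic acid) | Cc1cc(O)cc(O)c1C(=O)O | starting material
13 | benzyl 2,4-bis(benzyloxy)-6-methylbenzoate | Cc1cc(OCc2ccccc2)cc(OCc2ccccc2)c1C(=O)OCc1ccccc1 | intermediate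
14 | 2,4-bis(benzyloxy)-6-methylbenzoic acid | Cc1cc(OCc2ccccc2)cc(OCc2ccccc2)c1C(=O)O | intermediate
15 | 2,4-bis(benzyloxy)-6-methylbenzoic trifluoroacetic anhydride (not isolated) | Cc1cc(OCc2ccccc2)cc(OCc2ccccc2)c1C(=O)OC(=O)C(F)(F)F | intermediate
16 | benzyl 4-{[2,4-bis(benzyloxy)-6-methylbenzoyl]oxy}-6-ethoxy-2-heptylbenzoate | CCCCCCCc1cc(OC(=O)c2c(C)cc(OCc3ccccc3)cc2OCc2ccccc2)cc(OCC)c1C(=O)OCc1ccccc1 | intermediate
17 | 4-[(2,4-dihydroxy-6-methylbenzoyl)oxy]-2-heptyl-6-hydroxybenzoic acid | CCCCCCCc1cc(OC(=O)c2c(C)cc(O)cc2O)cc(O)c1C(=O)O | target

## Step count and least certain steps

Total: 8 steps. Longest linear sequence: 6 steps (1 → 2 → 4 → 5 → 11 → 16 → 17, steps 1–4, 7 and 8). The ring B acid 14 is made in 2 steps beside it.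

**Step 4 (key step, proposed new method).** Three things are most likely to go wrong.
- Ketene 7 may be captured by 6 through the ester carbonyl oxygen. After the alkyne carbon has bonded to the ketene carbonyl carbon, closure can occur at oxygen (hetero-(4+2), a six-membered oxygen ring) instead of at carbon (the four-membered ring), because the ester makes 7 an acylketene-type heterodiene.
- Dienylketene 9 may close through the ester carbonyl oxygen when the ester, not the vinyl group, lies cis to the ketene.
- The very electrophilic 7 may dimerize or be hydrated if the alkyne concentration is low or the solvent is wet.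

The fallback uses known chemistry only and sets out from 3. SnCl2-catalysed Roskamp homologation of octanal with 3 gives benzyl 3-oxodecanoate F1. The known base-mediated condensation of a 3-oxo ester with diketene (NaH, THF: C-acetoacetylation, then aldol closure onto the heptyl ketone and dehydration) gives benzyl 2-heptyl-4,6-dihydroxybenzoate F2 (the compound labelled A3 above). Its 6-hydroxyl is hydrogen-bonded to the ester, so acylation with 14 and (CF3CO)2O goes to O4 and gives benzyl 4-{[2,4-bis(benzyloxy)-6-methylbenzoyl]oxy}-2-heptyl-6-hydroxybenzoate F3 (the compound labelled A1 above). Hydrogenolysis (H2, Pd/C, EtOAc) then comes back to the route at 17.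

**Step 8.** The ethyl ether is dealkylated more slowly than a methyl ether, and the benzyl ester more slowly than the aryl benzyl ethers. The likely failures are incomplete alkyl–oxygen cleavage at these two sites or, if the mixture is pushed to higher temperature, acyl–oxygen cleavage of the depside link, decarboxylation of the liberated acid and ring benzylation. The fallback moves the Lewis-acid step ahead of the depside bond and sets out from 11. BCl3 with pentamethylbenzene on this robust monocyclic ester removes the ethyl ether and the benzyl ester to give 2-heptyl-4,6-dihydroxybenzoic acid F4 (the compound labelled A5 above). Carboxylate alkylation (BnBr, KHCO3, DMF) gives benzyl 2-heptyl-4,6-dihydroxybenzoate F2. Acylation at O4 with 14 and (CF3CO)2O gives benzyl 4-{[2,4-bis(benzyloxy)-6-methylbenzoyl]oxy}-2-heptyl-6-hydroxybenzoate F3, and hydrogenolysis (H2, Pd/C) comes back to the route at 17.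

**Step 2.** The diazo ester may add to the C=C bond of enal 2 by 1,3-dipolar cycloaddition if the temperature rises before the aldol addition is complete. The amide base may deprotonate the enal at its allylic position, and the lithium aldolate may revert on warming. The fallback introduces the diazo group after the carbon–carbon bond is made and sets out from 2. Reformatsky addition of benzyl bromoacetate (Zn, THF) gives benzyl 3-hydroxy-4-methylideneundecanoate F5. Oxidation with Dess–Martin periodinane gives benzyl 4-methylidene-3-oxoundecanoate F6. Regitz diazo transfer (4-acetamidobenzenesulfonyl azide, Et3N, MeCN) comes back to the route at 5.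

## Further compounds

F1 | step 4 | benzyl 3-oxodecanoate | CCCCCCCC(=O)CC(=O)OCc1ccccc1
F2 | step 4 | benzyl 2-heptyl-4,6-dihydroxybenzoate | CCCCCCCc1cc(O)cc(O)c1C(=O)OCc1ccccc1
F3 | step 4 | benzyl 4-{[2,4-bis(benzyloxy)-6-methylbenzoyl]oxy}-2-heptyl-6-hydroxybenzoate | CCCCCCCc1cc(OC(=O)c2c(C)cc(OCc3ccccc3)cc2OCc2ccccc2)cc(O)c1C(=O)OCc1ccccc1
F4 | step 8 | 2-heptyl-4,6-dihydroxybenzoic acid | CCCCCCCc1cc(O)cc(O)c1C(=O)O
F5 | step 2 | benzyl 3-hydroxy-4-methylideneundecanoate | CCCCCCCC(=C)C(O)CC(=O)OCc1ccccc1
F6 | step 2 | benzyl 4-methylidene-3-oxoundecanoate | CCCCCCCC(=C)C(=O)CC(=O)OCc1ccccc1
A1 | alternative 1 | benzyl 4-{[2,4-bis(benzyloxy)-6-methylbenzoyl]oxy}-2-heptyl-6-hydroxybenzoate | CCCCCCCc1cc(OC(=O)c2c(C)cc(OCc3ccccc3)cc2OCc2ccccc2)cc(O)c1C(=O)OCc1ccccc1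
A2 | alternative 1 | 1,5-bis(benzyloxy)-2-iodo-3-methylbenzene | Cc1cc(OCc2ccccc2)cc(OCc2ccccc2)c1I
A3 | alternative 1 | benzyl 2-heptyl-4,6-dihydroxybenzoate | CCCCCCCc1cc(O)cc(O)c1C(=O)OCc1ccccc1
A4 | alternative 2 | 3,5,7-trioxotetradecanoic acid | CCCCCCCC(=O)CC(=O)CC(=O)CC(=O)O
A5 | alternative 2 | 2-heptyl-4,6-dihydroxybenzoic acid | CCCCCCCc1cc(O)cc(O)c1C(=O)O
A6 | alternative 3 | benzyl dec-2-ynoate | CCCCCCCC#CC(=O)OCc1ccccc1
A7 | alternative 3 | 1,1-dimethoxy-3-(trimethylsilyloxy)buta-1,3-diene | COC(OC)=CC(=C)O[Si](C)(C)C
A8 | alternative 3 | benzyl 2-heptyl-4-hydroxy-6-methoxybenzoate | CCCCCCCc1cc(O)cc(OC)c1C(=O)OCc1ccccc1
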